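## Retrosynthetic overview

1. Target 15 ⇐ acyclic triflate 13 by one double cation–olefin cyclisation in which C6 of a tetrasubstituted vinylsilane reacts twice: C6–C11 (ring A, bromonium from the C10/C11 bromochloride, ipso loss of Me3Si), then C6–C1 (ring B, spiro centre, C7=CH2 by proton loss).
2. 13 ⇐ alcohol 12 ⇐ (Z)-allylic alcohol 11 by Ti-catalysed enantioselective bromochlorination (sets C2 and C3).
3. 11 ⇐ prenol dianion + allylic bromide 9 (C4–C5); 9 ⇐ alcohol 8 ⇐ dianion of silylprenol 6 + triflate 3 (C8–C9).
4. 3 ⇐ prenol by the same bromochlorination with the mirror-image ligand (sets C10); 6 ⇐ 1-(trimethylsilyl)propyne.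
5. Ring order: ring A first, ring B second, both in the last operation; no ring exists before it.

Assumption: atom labels C1–C15 are chamigrene/farnesane labels (ring B = C1–C6, ring A = C6–C11, C6 spiro, C14 = exocyclic CH2), and the chiral tridentate Schiff-base ligand for the Ti-mediated bromochlorination is available as both enantiomers (L* is the one that gives (R)-2, ent-L* its mirror image).

## Route

Step 1
Reactants: 1 3-methylbut-2-en-1-ol (prenol)
Product: 2 (2R)-2-bromo-3-chloro-3-methylbutan-1-ol
Conditions: NBS, ClTi(OiPr)3, L* (20 mol%), hexanes, −20 °C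
Reagents that add atoms: N-bromosuccinimide, O=C1CCC(=O)N1Br; chlorotitanium triisopropoxide, CC(C)O[Ti](Cl)(OC(C)C)OC(C)C
Why: Ti-alkoxide-directed catalytic enantioselective bromochlorination of an allylic alcohol, in which Br+ goes to the alkene face chosen by the chiral Ti complex and chloride adds anti at the tertiary carbon (Markovnikov), so that C10 of the target is set as R.

Step 2
Reactants: 2 (2R)-2-bromo-3-chloro-3-methylbutan-1-ol
Product: 3 (2R)-2-bromo-3-chloro-3-methylbutyl trifluoromethanesulfonate
Conditions: Tf2O, 2,6-lutidine, CH2Cl2, −78 °C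
Reagents that add atoms: trifluoromethanesulfonic anhydride, O=S(=O)(OS(=O)(=O)C(F)(F)F)C(F)(F)F
Why: O-sulfonylation (triflate formation) of the primary alcohol at low temperature with a hindered base gives a reactive alkylating agent without touching the stereocentre.

Step 3
Reactants: 4 trimethyl(prop-1-yn-1-yl)silane
Product: 6 3-methyl-2-(trimethylsilyl)but-2-en-1-ol, via alkenylalane 5 (not isolated)
Conditions: Me3Al, Cp2ZrCl2 (cat.), ClCH2CH2Cl, rt; then n-BuLi, (CH2O)n, THF, −78 °C → rt
Reagents that add atoms: trimethylaluminium, C[Al](C)C; formaldehyde (as paraformaldehyde), C=O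
Why: Zr-catalysed methylalumination of a silylalkyne (Negishi carboalumination) puts Al on the silicon-bearing carbon and the derived alanate is hydroxymethylated by formaldehyde; no stereochemistry is at stake because the new alkene carbon carries two methyl groups.

Step 4
Reactants: 6 3-methyl-2-(trimethylsilyl)but-2-en-1-ol; 3 (2R)-2-bromo-3-chloro-3-methylbutyl trifluoromethanesulfonate
Product: 8 (2E,6R)-6-bromo-7-chloro-3,7-dimethyl-2-(trimethylsilyl)oct-2-en-1-ol, via dianion 7 (not isolated)
Conditions: n-BuLi (2.2 equiv), TMEDA, Et2O, 0 °C → rt; then CuBr·SMe2 (10 mol%), 3, THF, −78 → −30 °C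
Reagents that add atoms: none
Why: Alkoxide-directed allylic lithiation (as for the dianion of prenol, here helped by silicon) removes a proton from the methyl cis to CH2OLi, and SN2 alkylation of the allyl anion at its CH2 terminus by the primary triflate forms C8–C9 with C5 and C8 cis (2E), while C10 is untouched and stays R.

Step 5
Reactants: 8 (2E,6R)-6-bromo-7-chloro-3,7-dimethyl-2-(trimethylsilyl)oct-2-en-1-ol
Product: 9 [(2E,6R)-1,6-dibromo-7-chloro-3,7-dimethyloct-2-en-2-yl]trimethylsilane
Conditions: CBr4, PPh3, CH2Cl2, 0 °C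
Reagents that add atoms: carbon tetrabromide, BrC(Br)(Br)Br
Why: Appel bromination converts the primary allylic alcohol into the bromide under neutral conditions, SN2′ being blocked by the tetrasubstituted alkene and the secondary bromide and tertiary chloride being inert.

Step 6
Reactants: 1 3-methylbut-2-en-1-ol (prenol); 9 [(2E,6R)-1,6-dibromo-7-chloro-3,7-dimethyloct-2-en-2-yl]trimethylsilane
Product: 11 (2Z,6E,10R)-10-bromo-11-chloro-3,7,11-trimethyl-6-(trimethylsilyl)dodeca-2,6-dien-1-ol, via dianion 10 (not isolated)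
Conditions: 1, n-BuLi (2 equiv), TMEDA, Et2O, rt; then 9, THF, −78 °C
Reagents that add atoms: none
Why: C-alkylation of the prenol dianion at its CH2Li terminus (the classical route to nerol-type alcohols) forms C4–C5 and gives the 2Z allylic alcohol because the lithiated methyl is the one cis to CH2OLi, and at −78 °C SN2 at the allylic bromide is faster than any reaction at the hindered secondary bromide or the tertiary chloride.

Step 7
Reactants: 11 (2Z,6E,10R)-10-bromo-11-chloro-3,7,11-trimethyl-6-(trimethylsilyl)dodeca-2,6-dien-1-ol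
Product: 12 (2S,3S,6E,10R)-2,10-dibromo-3,11-dichloro-3,7,11-trimethyl-6-(trimethylsilyl)dodec-6-en-1-ol
Conditions: NBS, ClTi(OiPr)3, ent-L* (20 mol%), hexanes, −20 °C
Reagents that add atoms: N-bromosuccinimide, O=C1CCC(=O)N1Br; chlorotitanium triisopropoxide, CC(C)O[Ti](Cl)(OC(C)C)OC(C)C
Why: Second Ti-directed enantioselective bromochlorination, now of a (Z)-trisubstituted allylic alcohol, in which OH-bound titanium confines the reaction to C2=C3 and anti addition (Br at C2, Cl at tertiary C3) under control of ent-L* (sense at C2 opposite to step 1) sets 2S,3S, the later trans Br/Cl pair of ring B.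

Step 8
Reactants: 12 (2S,3S,6E,10R)-2,10-dibromo-3,11-dichloro-3,7,11-trimethyl-6-(trimethylsilyl)dodec-6-en-1-ol
Product: 15 (2R,6S,8S,9S)-2,8-dibromo-9-chloro-1,1,9-trimethyl-5-methylidenespiro[5.5]undecane, via triflate 13 (not isolated), via monocycle 14 (not isolated)
Conditions: Tf2O, 2,6-di-tert-butyl-4-methylpyridine, CH2Cl2, −78 °C; then (CF3)2CHOH (0.01 M), −40 °C → rt
Reagents that add atoms: none
Why: Proposed new method: in HFIP the tertiary chloride at C11 ionises with anchimeric help from the C10 bromine (bromonium ion, C10 stays R), the vinylsilane attacks it through C6 in a six-membered chair (ipso attack, β-silyl cation at C7) and loses Me3Si+ to give the ring-A alkene 14, whose C6 then displaces the Br-assisted primary triflate at C1 in a 6-exo closure that creates the spiro centre with C2–Br antiperiplanar to the new bond (equatorial), Cl equatorial and the CMe2 side of ring A equatorial on ring B (6S), after which the C7 cation loses a methyl proton to the hindered base to give the exocyclic alkene (its ring-alkene isomer is the expected by-product, removed on AgNO3–silica); should ring B close first, ipso substitution with retention and the 6E geometry (C5 cis to C8) lead to the same 6S centre; closest known reactions are the solvolytic bromonium cyclisation of enantioenriched bromochlorides onto tetrasubstituted alkenes, vinylsilane-terminated (ipso) cation–olefin cyclisations and π-cyclisation of primary sulfonates.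

## Compound list

1 | 3-methylbut-2-en-1-ol (prenol) | CC(C)=CCO | starting material
2 | (2R)-2-bromo-3-chloro-3-methylbutan-1-ol | OC[C@@H](Br)C(C)(C)Cl | intermediate
3 | (2R)-2-bromo-3-chloro-3-methylbutyl trifluoromethanesulfonate | O=S(=O)(OC[C@@H](Br)C(C)(C)Cl)C(F)(F)F | intermediate
4 | trimethyl(prop-1-yn-1-yl)silane | CC#C[Si](C)(C)C | starting material
5 | dimethyl[2-methyl-1-(trimethylsilyl)prop-1-en-1-yl]alane | CC(C)=C([Si](C)(C)C)[Al](C)C | intermediate
6 | 3-methyl-2-(trimethylsilyl)but-2-en-1-ol | CC(C)=C(CO)[Si](C)(C)C | intermediate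
7 | lithium (2E)-4-lithio-3-methyl-2-(trimethylsilyl)but-2-en-1-olate (dianion of 6, CH2Li cis to CH2OLi) | [Li]OC/C(=C(\C[Li])C)[Si](C)(C)C | intermediate
8 | (2E,6R)-6-bromo-7-chloro-3,7-dimethyl-2-(trimethylsilyl)oct-2-en-1-ol | OC/C(=C(\CC[C@@H](Br)C(C)(C)Cl)C)[Si](C)(C)C | intermediate
9 | [(2E,6R)-1,6-dibromo-7-chloro-3,7-dimethyloct-2-en-2-yl]trimethylsilane | BrC/C(=C(\CC[C@@H](Br)C(C)(C)Cl)C)[Si](C)(C)C | intermediate
10 | lithium (2Z)-4-lithio-3-methylbut-2-en-1-olate (dianion of prenol) | [Li]OC/C=C(\C[Li])C | intermediate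
11 | (2Z,6E,10R)-10-bromo-11-chloro-3,7,11-trimethyl-6-(trimethylsilyl)dodeca-2,6-dien-1-ol | OC/C=C(\CC/C(=C(\CC[C@@H](Br)C(C)(C)Cl)C)[Si](C)(C)C)C | intermediate
12 | (2S,3S,6E,10R)-2,10-dibromo-3,11-dichloro-3,7,11-trimethyl-6-(trimethylsilyl)dodec-6-en-1-ol | OC[C@H](Br)[C@@](C)(Cl)CC/C(=C(\CC[C@@H](Br)C(C)(C)Cl)C)[Si](C)(C)C | intermediate
13 | (2S,3S,6E,10R)-2,10-dibromo-3,11-dichloro-3,7,11-trimethyl-6-(trimethylsilyl)dodec-6-en-1-yl trifluoromethanesulfonate | O=S(=O)(OC[C@H](Br)[C@@](C)(Cl)CC/C(=C(\CC[C@@H](Br)C(C)(C)Cl)C)[Si](C)(C)C)C(F)(F)F | intermediate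
14 | (2S,3S)-2-bromo-5-[(5R)-5-bromo-2,6,6-trimethylcyclohex-1-en-1-yl]-3-chloro-3-methylpentyl trifluoromethanesulfonate | O=S(=O)(OC[C@H](Br)[C@@](C)(Cl)CCC1=C(C)CC[C@@H](Br)C1(C)C)C(F)(F)F | intermediate
15 | (2R,6S,8S,9S)-2,8-dibromo-9-chloro-1,1,9-trimethyl-5-methylidenespiro[5.5]undecane, i.e. (2S,3S,6S,10R)-2,10-dibromo-3-chloro-β-chamigrene | C=C1CC[C@@H](Br)C(C)(C)[C@]12CC[C@](C)(Cl)[C@@H](Br)C2 | target

## Step count and risks

Total steps: 8. Longest linear sequence: 7 (steps 1, 2, 4, 5, 6, 7, 8; the branch through step 3 is 6).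

The three steps most likely to fail:

Step 8 (the double cyclisation). The order of the two ionisations is not controlled, the vinylsilane can be protodesilylated, and the final proton loss can give the ring-alkene isomer. Fallback: separate the two ring closures. From 12, the free alcohol is solvolysed in HFIP with the hindered pyridine, so that only the C10/C11 bromochloride can react. Ipso cyclisation gives the ring-A alcohol (2S,3S)-2-bromo-5-[(5R)-5-bromo-2,6,6-trimethylcyclohex-1-en-1-yl]-3-chloro-3-methylpentan-1-ol F1, which is purified. Triflation of F1 at −78 °C gives 14, where the fallback rejoins the route; 14 then closes ring B on warming as in step 8.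

Step 7 (NBS and a Lewis-acidic Ti reagent beside an electron-rich tetrasubstituted vinylsilane, on a Z substrate). Fallback: remove the vinylsilane before the halogenation. From 11, buffered HFIP solvolysis closes ring A and gives (2Z)-5-[(5R)-5-bromo-2,6,6-trimethylcyclohex-1-en-1-yl]-3-methylpent-2-en-1-ol F2. The Ti-directed bromochlorination is then run on F2, whose hindered ring alkene is not OH-directed, and gives the alcohol F1 described above. Triflation of F1 gives 14, where the route is rejoined.

Step 6 (a strongly basic dianion meets a substrate with a secondary bromide, a tertiary chloride and a 2-silylallyl bromide). Fallback: build the Z-allylic alcohol by carbonyl chemistry. From 9, C-alkylation of allyl acetoacetate (K2CO3, acetone) gives allyl (4E,8R)-2-acetyl-8-bromo-9-chloro-5,9-dimethyl-4-(trimethylsilyl)dec-4-enoate F3 (both C2 epimers). Pd(PPh3)4 with morpholine removes the allyl ester with loss of CO2 and gives the methyl ketone (5E,9R)-9-bromo-10-chloro-6,10-dimethyl-5-(trimethylsilyl)undec-5-en-2-one F4. A Z-selective Horner–Wadsworth–Emmons olefination of the Still–Gennari type (methyl bis(2,2,2-trifluoroethyl)phosphonoacetate, KHMDS, 18-crown-6, −78 °C) gives methyl (2Z,6E,10R)-10-bromo-11-chloro-3,7,11-trimethyl-6-(trimethylsilyl)dodeca-2,6-dienoate F5, the minor 2E isomer being removed by chromatography. DIBAL-H at −78 °C reduces F5 to 11, where the route is rejoined.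

Further compounds
F1 | step 8 | (2S,3S)-2-bromo-5-[(5R)-5-bromo-2,6,6-trimethylcyclohex-1-en-1-yl]-3-chloro-3-methylpentan-1-ol | OC[C@H](Br)[C@@](C)(Cl)CCC1=C(C)CC[C@@H](Br)C1(C)C
F2 | step 7 | (2Z)-5-[(5R)-5-bromo-2,6,6-trimethylcyclohex-1-en-1-yl]-3-methylpent-2-en-1-ol | OC/C=C(\CCC1=C(C)CC[C@@H](Br)C1(C)C)C
F3 | step 6 | allyl (4E,8R)-2-acetyl-8-bromo-9-chloro-5,9-dimethyl-4-(trimethylsilyl)dec-4-enoate | C=CCOC(=O)C(C(C)=O)C/C(=C(\CC[C@@H](Br)C(C)(C)Cl)C)[Si](C)(C)C
F4 | step 6 | (5E,9R)-9-bromo-10-chloro-6,10-dimethyl-5-(trimethylsilyl)undec-5-en-2-one | CC(=O)CC/C(=C(\CC[C@@H](Br)C(C)(C)Cl)C)[Si](C)(C)C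
F5 | step 6 | methyl (2Z,6E,10R)-10-bromo-11-chloro-3,7,11-trimethyl-6-(trimethylsilyl)dodeca-2,6-dienoate | COC(=O)/C=C(\CC/C(=C(\CC[C@@H](Br)C(C)(C)Cl)C)[Si](C)(C)C)C
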